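The target is an ester of a labdane alcohol and a 9,10-seco-drimane acid; the ester bond is made last. In the labdane, ring A has no stereocentre at C1–C3 and carries the C20 methyl on C10, so C1/C10/C20 map onto the isopropenyl group of (S)-limonene, whose stereocentre becomes C9. A thermal intramolecular Diels–Alder reaction of a 2-silyloxy-3-methyldiene (C2–C5) with this isopropenyl group, linked by C6–C9, forms C1–C2 and C5–C10 at once, closes rings A and B and relays C9 to C10 and C5. The resulting C3 silyl enol ether is hydroxymethylated to set C4 and then deoxygenated.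

Key step: step 8

Remark: labdane numbering (C1–C20) is used for the decalin fragment and primed numbers (C1'–C5') for the chain of the acid; (S)-(−)-limonene, β-cyclocitral and all reagents are taken as commercial.

Step 1
Reactants: 1 (S)-(−)-limonene
Product: 2 (3S)-6-oxo-3-(prop-1-en-2-yl)heptanal
Conditions: O3 (1.0 equiv, Sudan Red 7B as end-point indicator), CH2Cl2/MeOH, −78 °C; then Me2S, −78 °C → rt
Reagents that add atoms: ozone, [O-][O+]=O
Why: Chemoselective ozonolysis with reductive work-up, in which the electron-rich trisubstituted ring alkene is cleaved well before the 1,1-disubstituted isopropenyl group and the stereocentre (the future C9) is not touched.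

Step 2
Reactants: 2 (3S)-6-oxo-3-(prop-1-en-2-yl)heptanal
Product: 3 (3R)-2-methylidene-6-oxo-3-(prop-1-en-2-yl)heptanal
Conditions: 37% aq. HCHO (1.1 equiv), pyrrolidine (10 mol %), EtCO2H (10 mol %), i-PrOH, 45 °C, short reaction time
Reagents that add atoms: formaldehyde, C=O
Why: Amine-catalysed Mannich condensation–elimination (α-methylenation of an aldehyde), in which the aldehyde forms its enamine much faster than the methyl ketone, so that C8 gains the carbon that becomes C7 while the ketone and the C9 stereocentre should survive a short reaction time.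

Step 3
Reactants: 3 (3R)-2-methylidene-6-oxo-3-(prop-1-en-2-yl)heptanal
Product: 4 (5R)-5-(3-hydroxyprop-1-en-2-yl)-6-methylhept-6-en-2-one
Conditions: LiAlH(OtBu)3 (1.1 equiv), THF, −78 °C
Reagents that add atoms: none
Why: Chemoselective 1,2-reduction, since the bulky alkoxyaluminium hydride reduces an aldehyde much faster than a methyl ketone at −78 °C and adds 1,2 to the enal, which should give the 2-substituted allylic alcohol with the ketone kept.

Step 4
Reactants: 4 (5R)-5-(3-hydroxyprop-1-en-2-yl)-6-methylhept-6-en-2-one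
Product: 5 methyl (2E,6R)-6-(3-hydroxyprop-1-en-2-yl)-3,7-dimethylocta-2,7-dienoate
Conditions: (MeO)2P(O)CH2CO2Me (2 equiv), NaH (3 equiv), THF, 0 → 50 °C; the (2Z) isomer expected as minor product is removed by chromatography
Reagents that add atoms: trimethyl phosphonoacetate, COC(=O)CP(=O)(OC)OC
Why: Horner–Wadsworth–Emmons olefination of the methyl ketone (the free primary alcohol only consumes base) should give mainly the (E)-β-methyl enoate with the ester trans to the longer chain, and no stereocentre is formed.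

Step 5
Reactants: 5 methyl (2E,6R)-6-(3-hydroxyprop-1-en-2-yl)-3,7-dimethylocta-2,7-dienoate
Product: 7 methyl (2E,6R)-3,7-dimethyl-6-(5-oxopent-1-en-2-yl)octa-2,7-dienoate, via allyl vinyl ether 6 (not isolated)
Conditions: n-butyl vinyl ether (solvent), Pd(OCOCF3)2 (2 mol %), 4,7-diphenyl-1,10-phenanthroline (2 mol %), Et3N (cat.), 75 °C; evaporate; PhMe, BHT (cat.), 150 °C, sealed tube
Reagents that add atoms: n-butyl vinyl ether, C=COCCCC
Why: Palladium-catalysed vinyl transfer to the primary allylic alcohol followed by an aliphatic Claisen rearrangement ([3,3]-sigmatropic), in which the new C6–C7 bond forms at the methylidene carbon and the former carbinol carbon becomes the C17 methylidene, so the 2-substituted 4-pentenal (C5–C8, C17) arises without touching C9.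

Step 6
Reactants: 7 methyl (2E,6R)-3,7-dimethyl-6-(5-oxopent-1-en-2-yl)octa-2,7-dienoate
Product: 8 methyl (2E,6R)-3,7-dimethyl-6-[(5E)-6-methyl-7-oxoocta-1,5-dien-2-yl]octa-2,7-dienoate
Conditions: Ph3P=C(CH3)C(O)CH3 (1.3 equiv), PhMe, 100 °C
Reagents that add atoms: 3-(triphenyl-λ5-phosphanylidene)butan-2-one, CC(=O)C(C)=P(c1ccccc1)(c1ccccc1)c1ccccc1
Why: Wittig olefination of the aldehyde with a stabilised α-branched acyl ylide should give the (E)-trisubstituted enone (C3 carbonyl trans to C6) and leaves the enoate alone.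

Step 7
Reactants: 8 methyl (2E,6R)-3,7-dimethyl-6-[(5E)-6-methyl-7-oxoocta-1,5-dien-2-yl]octa-2,7-dienoate
Product: 9 methyl (2E,6R)-3,7-dimethyl-6-{(5E)-6-methyl-7-[(triethylsilyl)oxy]octa-1,5,7-trien-2-yl}octa-2,7-dienoate
Conditions: Et3SiOTf (1.2 equiv), Et3N (2 equiv), CH2Cl2, −78 → 0 °C; non-aqueous work-up
Reagents that add atoms: triethylsilyl trifluoromethanesulfonate, CC[Si](CC)(CC)OS(=O)(=O)C(F)(F)F
Why: Soft enolisation of the methyl ketone (silyl triflate with a tertiary amine) removes a proton from the acetyl methyl group and should give the cross-conjugated 2-silyloxy-1,3-diene with the (E)-C4=C5 bond retained, while the less acidic enoate is not silylated.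

Step 8
Reactants: 9 methyl (2E,6R)-3,7-dimethyl-6-{(5E)-6-methyl-7-[(triethylsilyl)oxy]octa-1,5,7-trien-2-yl}octa-2,7-dienoate
Product: 10 methyl (2E)-3-methyl-5-{(1S,4aR,8aR)-5,8a-dimethyl-2-methylidene-6-[(triethylsilyl)oxy]-1,2,3,4,4a,7,8,8a-octahydronaphthalen-1-yl}pent-2-enoate
Conditions: PhMe (0.01 M), BHT (10 mol %), Et3N (0.1 equiv), base-washed sealed tube, 190 °C
Reagents that add atoms: none
Why: A concerted thermal [4+2] cycloaddition (type 1 intramolecular Diels–Alder reaction of a 1,7,9-decatriene) between the electron-rich 2-silyloxy-3-methyldiene C2=C3–C4=C5 and the isopropenyl unit C1=C10 forms C1–C2 and C5–C10 together, the closest known reactions being thermal intramolecular Diels–Alder reactions of unactivated decatrienes and of 2-silyloxydienes. Ring A closes as the six-membered ring of the cycloaddition itself and ring B through the four-carbon tether C6–C9 in the fused mode, because the bridged mode and addition to the C8 methylidene (two-atom tether) or to the distant enoate would need strained or medium rings. C10 and C5 are set in the anti transition state with a chair-like tether, in which the small C20 methyl sits endo (axial on the forming ring B) and the branched C9 exo, and the (E)-C4=C5 geometry places H-5 trans to that methyl, so a trans-decalin should result. The π-face is chosen by C9, the only stereocentre present: its side chain takes the equatorial site of the chair and its hydrogen points towards the CH2 of the dienophile (least allylic strain), which gives 9α-H and 10β-CH3. The step needs periselectivity, trans ring fusion and facial control; the first is secured by the tether length, the second is helped by the sp2 C8, which removes one 1,3-diaxial contact of the axial methyl, and the third rests on the equatorial preference of the C9 chain. The cycloaddition also delivers the silyl enol ether regiospecifically as C3=C4, ready for quaternisation of C4.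

Step 9
Reactants: 10 methyl (2E)-3-methyl-5-{(1S,4aR,8aR)-5,8a-dimethyl-2-methylidene-6-[(triethylsilyl)oxy]-1,2,3,4,4a,7,8,8a-octahydronaphthalen-1-yl}pent-2-enoate
Product: 11 methyl (2E)-5-[(1S,4aR,5R,8aR)-5-(hydroxymethyl)-5,8a-dimethyl-2-methylidene-6-oxodecahydronaphthalen-1-yl]-3-methylpent-2-enoate
Conditions: 37% aq. HCHO (excess), Yb(OTf)3 (20 mol %), THF, rt
Reagents that add atoms: formaldehyde, C=O
Why: Lewis-acid-catalysed Mukaiyama aldol reaction of the tetrasubstituted silyl enol ether with formaldehyde in aqueous medium, in which the electrophile should approach C4 from the α-face, away from the axial C10 methyl (a 1,3-diaxial contact on the β-face), to give the quaternary centre with equatorial CH2OH (C18) and axial CH3 (C19).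

Step 10
Reactants: 11 methyl (2E)-5-[(1S,4aR,5R,8aR)-5-(hydroxymethyl)-5,8a-dimethyl-2-methylidene-6-oxodecahydronaphthalen-1-yl]-3-methylpent-2-enoate
Product: 13 methyl (2E)-5-[(1S,4aR,5R,8aR)-5-(hydroxymethyl)-5,8a-dimethyl-2-methylidenedecahydronaphthalen-1-yl]-3-methylpent-2-enoate, via tosylhydrazone 12 (not isolated)
Conditions: TsNHNH2 (2 equiv), PPTS (cat.), EtOH, 70 °C; evaporate; catecholborane (4 equiv), CHCl3, 0 °C → rt; then NaOAc·3H2O, 60 °C
Reagents that add atoms: 4-methylbenzenesulfonohydrazide (its atoms stay only in 12), Cc1ccc(cc1)S(=O)(=O)NN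
Why: Deoxygenation of the C3 ketone by hydride reduction of its tosylhydrazone and loss of sulfinate and N2 from the diazene (a mild alternative to the Wolff–Kishner reduction) should tolerate the enoate, the exocyclic alkene and the free primary alcohol and creates no stereocentre.

Step 11
Reactants: 14 β-cyclocitral (2,6,6-trimethylcyclohex-1-ene-1-carbaldehyde)
Product: 15 β-cyclogeraniol, (2,6,6-trimethylcyclohex-1-en-1-yl)methanol
Conditions: NaBH4, MeOH, 0 °C
Reagents that add atoms: none
Why: Borohydride 1,2-reduction of the hindered, fully substituted enal gives the allylic alcohol needed for a directed epoxidation.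

Step 12
Reactants: 15 β-cyclogeraniol
Product: 16 [(1R,6R)-2,2,6-trimethyl-7-oxabicyclo[4.1.0]heptan-1-yl]methanol
Conditions: Ti(OiPr)4 (0.2 equiv), D-(−)-diethyl tartrate (0.24 equiv), t-BuOOH (2 equiv, in decane), 4 Å molecular sieves, CH2Cl2, −20 °C
Reagents that add atoms: tert-butyl hydroperoxide, CC(C)(C)OO
Why: Sharpless asymmetric epoxidation of the tetrasubstituted allylic alcohol, in which the unnatural D-(−)-tartrate directs oxygen to the face that gives the (1R,6R)-epoxy alcohol (the mirror image of the face taken with geraniol and L-(+)-tartrate) and thereby fixes the future tertiary carbinol.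

Step 13
Reactants: 16 [(1R,6R)-2,2,6-trimethyl-7-oxabicyclo[4.1.0]heptan-1-yl]methanol
Product: 18 (3E)-4-[(1S,6R)-2,2,6-trimethyl-7-oxabicyclo[4.1.0]heptan-1-yl]but-3-en-2-one, via epoxy aldehyde 17 (not isolated)
Conditions: Dess–Martin periodinane (1.3 equiv), NaHCO3, CH2Cl2, 0 °C → rt; then Ph3P=CHC(O)CH3 (2 equiv), 40 °C
Reagents that add atoms: 1-(triphenyl-λ5-phosphanylidene)propan-2-one, CC(=O)C=P(c1ccccc1)(c1ccccc1)c1ccccc1
Why: Oxidation to the non-enolisable epoxy aldehyde and Wittig olefination with a stabilised ylide in one pot should give the (E)-γ,δ-epoxy enone without change at the two epoxide carbons.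

Step 14
Reactants: 18 (3E)-4-[(1S,6R)-2,2,6-trimethyl-7-oxabicyclo[4.1.0]heptan-1-yl]but-3-en-2-one
Product: 19 (4Z)-4-[(2R)-2-hydroxy-2,6,6-trimethylcyclohexylidene]butan-2-one
Conditions: SmI2 (2.5 equiv), THF/MeOH, −90 °C
Reagents that add atoms: none
Why: Reductive opening of a γ,δ-epoxy-α,β-unsaturated ketone by single-electron transfer, in which the dienolate expels the allylic C–O bond and is protonated at the α-carbon, so the C–O bond at the methyl-bearing carbon keeps its configuration while the neighbouring ring carbon becomes sp2 (either alkene geometry serves in step 15).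

Step 15
Reactants: 19 (4Z)-4-[(2R)-2-hydroxy-2,6,6-trimethylcyclohexylidene]butan-2-one
Product: 20 4-[(1R,2R)-2-hydroxy-2,6,6-trimethylcyclohexyl]butan-2-one
Conditions: [Ir(cod)(PCy3)(py)]PF6 (5 mol %), H2 (1–4 atm), CH2Cl2, rt
Reagents that add atoms: none
Why: Hydroxyl-directed homogeneous hydrogenation, in which the tertiary allylic alcohol binds the cationic iridium and hydrogen is delivered to the exocyclic alkene on the face of the OH group, so the new ring CH carries its hydrogen cis and its side chain trans to the hydroxyl.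

Step 16
Reactants: 20 4-[(1R,2R)-2-hydroxy-2,6,6-trimethylcyclohexyl]butan-2-one
Product: 21 methyl (2E)-5-[(1R,2R)-2-hydroxy-2,6,6-trimethylcyclohexyl]-3-methylpent-2-enoate
Conditions: (MeO)2P(O)CH2CO2Me (2.5 equiv), NaH (3.5 equiv), THF, 0 → 60 °C; the (2Z) isomer expected as minor product is removed by chromatography
Reagents that add atoms: trimethyl phosphonoacetate, COC(=O)CP(=O)(OC)OC
Why: Horner–Wadsworth–Emmons olefination of the methyl ketone, which reacts from the open form of its hemiketal, should give mainly the (E)-enoate, and the hindered tertiary alkoxide is not expected to add back to the β,β-disubstituted enoate.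

Step 17
Reactants: 21 methyl (2E)-5-[(1R,2R)-2-hydroxy-2,6,6-trimethylcyclohexyl]-3-methylpent-2-enoate
Product: 22 (1R,2R)-2-[(3E)-5-hydroxy-3-methylpent-3-en-1-yl]-1,3,3-trimethylcyclohexan-1-ol
Conditions: i-Bu2AlH (3.5 equiv), CH2Cl2, −78 °C; aqueous Rochelle salt
Reagents that add atoms: none
Why: 1,2-Reduction of the enoate by the aluminium hydride gives the geraniol-type (E)-allylic alcohol, the substrate class for which the sense of the following asymmetric hydrogenation is secure.

Step 18
Reactants: 22 (1R,2R)-2-[(3E)-5-hydroxy-3-methylpent-3-en-1-yl]-1,3,3-trimethylcyclohexan-1-ol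
Product: 23 (1R,2R)-2-[(3S)-5-hydroxy-3-methylpentyl]-1,3,3-trimethylcyclohexan-1-ol
Conditions: Ru(OAc)2[(R)-BINAP] (1 mol %), H2 (50 atm), MeOH, rt
Reagents that add atoms: none
Why: Noyori asymmetric hydrogenation of an (E)-allylic alcohol, in which the allylic OH binds ruthenium and the (R)-BINAP complex should deliver H2 to the face that gives the (3S)-methyl stereocentre, as for geraniol to (S)-citronellol, under catalyst control unaffected by the remote ring stereocentres.

Step 19
Reactants: 23 (1R,2R)-2-[(3S)-5-hydroxy-3-methylpentyl]-1,3,3-trimethylcyclohexan-1-ol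
Product: 24 (3S)-5-[(1R,2R)-2-hydroxy-2,6,6-trimethylcyclohexyl]-3-methylpentanoic acid
Conditions: TEMPO (10 mol %), NaClO2 (2 equiv), NaOCl (2 mol %), MeCN/phosphate buffer pH 6.7, 35 °C
Reagents that add atoms: sodium chlorite, [Na+].[O-]Cl=O
Why: Nitroxyl-catalysed oxidation of the primary alcohol through the aldehyde to the acid, in which the tertiary alcohol cannot be oxidised and the β-methyl stereocentre cannot epimerise.

Step 20
Reactants: 13 methyl (2E)-5-[(1S,4aR,5R,8aR)-5-(hydroxymethyl)-5,8a-dimethyl-2-methylidenedecahydronaphthalen-1-yl]-3-methylpent-2-enoate; 24 (3S)-5-[(1R,2R)-2-hydroxy-2,6,6-trimethylcyclohexyl]-3-methylpentanoic acid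
Product: 25 methyl (2E)-5-[(1S,4aR,5R,8aR)-5-({[(3S)-5-[(1R,2R)-2-hydroxy-2,6,6-trimethylcyclohexyl]-3-methylpentanoyl]oxy}methyl)-5,8a-dimethyl-2-methylidenedecahydronaphthalen-1-yl]-3-methylpent-2-enoate
Conditions: EDC·HCl (1.5 equiv), DMAP (0.5 equiv), CH2Cl2, 0 °C → rt
Reagents that add atoms: none
Why: Steglich esterification, in which the acyl-pyridinium intermediate acylates the neopentyl primary C18 alcohol while the tertiary alcohol of the acid is too hindered to compete, and no stereocentre is affected.

Compound list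
1 | (S)-(−)-limonene, (4S)-1-methyl-4-(prop-1-en-2-yl)cyclohex-1-ene | C=C(C)[C@@H]1CC=C(C)CC1 | starting material
2 | (3S)-6-oxo-3-(prop-1-en-2-yl)heptanal | C=C(C)[C@H](CC=O)CCC(C)=O | intermediate
3 | (3R)-2-methylidene-6-oxo-3-(prop-1-en-2-yl)heptanal | C=C(C)[C@H](C(=C)C=O)CCC(C)=O | intermediate
4 | (5R)-5-(3-hydroxyprop-1-en-2-yl)-6-methylhept-6-en-2-one | C=C(C)[C@H](C(=C)CO)CCC(C)=O | intermediate
5 | methyl (2E,6R)-6-(3-hydroxyprop-1-en-2-yl)-3,7-dimethylocta-2,7-dienoate | C=C(C)[C@H](C(=C)CO)CC/C(C)=C/C(=O)OC | intermediate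
6 | methyl (2E,6R)-6-[3-(ethenyloxy)prop-1-en-2-yl]-3,7-dimethylocta-2,7-dienoate (allyl vinyl ether) | C=C(C)[C@H](C(=C)COC=C)CC/C(C)=C/C(=O)OC | intermediate
7 | methyl (2E,6R)-3,7-dimethyl-6-(5-oxopent-1-en-2-yl)octa-2,7-dienoate | C=C(C)[C@H](C(=C)CCC=O)CC/C(C)=C/C(=O)OC | intermediate
8 | methyl (2E,6R)-3,7-dimethyl-6-[(5E)-6-methyl-7-oxoocta-1,5-dien-2-yl]octa-2,7-dienoate | C=C(C)[C@H](C(=C)CC/C=C(\C)C(C)=O)CC/C(C)=C/C(=O)OC | intermediate
9 | methyl (2E,6R)-3,7-dimethyl-6-{(5E)-6-methyl-7-[(triethylsilyl)oxy]octa-1,5,7-trien-2-yl}octa-2,7-dienoate | C=C(C)[C@H](C(=C)CC/C=C(\C)C(=C)O[Si](CC)(CC)CC)CC/C(C)=C/C(=O)OC | intermediate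
10 | methyl (2E)-3-methyl-5-{(1S,4aR,8aR)-5,8a-dimethyl-2-methylidene-6-[(triethylsilyl)oxy]-1,2,3,4,4a,7,8,8a-octahydronaphthalen-1-yl}pent-2-enoate | C=C1CC[C@H]2C(C)=C(O[Si](CC)(CC)CC)CC[C@]2(C)[C@H]1CC/C(C)=C/C(=O)OC | intermediate
11 | methyl (2E)-5-[(1S,4aR,5R,8aR)-5-(hydroxymethyl)-5,8a-dimethyl-2-methylidene-6-oxodecahydronaphthalen-1-yl]-3-methylpent-2-enoate (methyl 18-hydroxy-3-oxolabda-8(17),13E-dien-15-oate) | C=C1CC[C@H]2[C@](C)(CO)C(=O)CC[C@]2(C)[C@H]1CC/C(C)=C/C(=O)OC | intermediate
12 | methyl (2E)-5-[(1S,4aR,5S,6E,8aR)-5-(hydroxymethyl)-5,8a-dimethyl-2-methylidene-6-{2-[(4-methylphenyl)sulfonyl]hydrazinylidene}decahydronaphthalen-1-yl]-3-methylpent-2-enoate (tosylhydrazone of 11) | C=C1CC[C@H]2[C@](C)(CO)/C(=N/NS(=O)(=O)c3ccc(C)cc3)CC[C@]2(C)[C@H]1CC/C(C)=C/C(=O)OC | intermediate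
13 | methyl (2E)-5-[(1S,4aR,5R,8aR)-5-(hydroxymethyl)-5,8a-dimethyl-2-methylidenedecahydronaphthalen-1-yl]-3-methylpent-2-enoate (methyl 18-hydroxylabda-8(17),13E-dien-15-oate) | C=C1CC[C@H]2[C@](C)(CO)CCC[C@]2(C)[C@H]1CC/C(C)=C/C(=O)OC | intermediate
14 | β-cyclocitral, 2,6,6-trimethylcyclohex-1-ene-1-carbaldehyde | CC1=C(C=O)C(C)(C)CCC1 | starting material
15 | β-cyclogeraniol, (2,6,6-trimethylcyclohex-1-en-1-yl)methanol | CC1=C(CO)C(C)(C)CCC1 | intermediate
16 | [(1R,6R)-2,2,6-trimethyl-7-oxabicyclo[4.1.0]heptan-1-yl]methanol | OC[C@@]12O[C@]1(C)CCCC2(C)C | intermediate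
17 | (1S,6R)-2,2,6-trimethyl-7-oxabicyclo[4.1.0]heptane-1-carbaldehyde | O=C[C@@]12O[C@]1(C)CCCC2(C)C | intermediate
18 | (3E)-4-[(1S,6R)-2,2,6-trimethyl-7-oxabicyclo[4.1.0]heptan-1-yl]but-3-en-2-one | CC(=O)/C=C/[C@@]12O[C@]1(C)CCCC2(C)C | intermediate
19 | (4Z)-4-[(2R)-2-hydroxy-2,6,6-trimethylcyclohexylidene]butan-2-one | CC(=O)C/C=C1/C(C)(C)CCC[C@@]1(C)O | intermediate
20 | 4-[(1R,2R)-2-hydroxy-2,6,6-trimethylcyclohexyl]butan-2-one | CC(=O)CC[C@@H]1C(C)(C)CCC[C@@]1(C)O | intermediate
21 | methyl (2E)-5-[(1R,2R)-2-hydroxy-2,6,6-trimethylcyclohexyl]-3-methylpent-2-enoate | COC(=O)/C=C(\C)CC[C@@H]1C(C)(C)CCC[C@@]1(C)O | intermediate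
22 | (1R,2R)-2-[(3E)-5-hydroxy-3-methylpent-3-en-1-yl]-1,3,3-trimethylcyclohexan-1-ol | OC/C=C(\C)CC[C@@H]1C(C)(C)CCC[C@@]1(C)O | intermediate
23 | (1R,2R)-2-[(3S)-5-hydroxy-3-methylpentyl]-1,3,3-trimethylcyclohexan-1-ol | OCC[C@@H](C)CC[C@@H]1C(C)(C)CCC[C@@]1(C)O | intermediate
24 | (3S)-5-[(1R,2R)-2-hydroxy-2,6,6-trimethylcyclohexyl]-3-methylpentanoic acid | OC(=O)C[C@@H](C)CC[C@@H]1C(C)(C)CCC[C@@]1(C)O | intermediate
25 | methyl (2E)-5-[(1S,4aR,5R,8aR)-5-({[(3S)-5-[(1R,2R)-2-hydroxy-2,6,6-trimethylcyclohexyl]-3-methylpentanoyl]oxy}methyl)-5,8a-dimethyl-2-methylidenedecahydronaphthalen-1-yl]-3-methylpent-2-enoate | C=C1CC[C@H]2[C@](C)(COC(=O)C[C@@H](C)CC[C@@H]3C(C)(C)CCC[C@@]3(C)O)CCC[C@]2(C)[C@H]1CC/C(C)=C/C(=O)OC | target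

Total step count: 20 (steps 1–10 labdane alcohol, steps 11–19 acid, step 20 coupling).
Longest linear sequence: 11 steps (steps 1–10 and step 20).

Steps most likely to fail

Step 8 (cycloaddition). The unactivated 1,1-disubstituted alkene may react too slowly at a temperature the silyl enol ether tolerates, and cis ring fusion or incomplete π-facial control by C9 may erode the diastereoselectivity. Fallback: from 9 the same two bonds would be made by a metal-catalysed formal [4+2] cycloaddition instead of a pericyclic one, with [RhCl(cod)]2 and AgSbF6 (a cationic monovalent rhodium catalyst) in 1,2-dichloroethane at 25–60 °C. This is the known rhodium-catalysed intramolecular cycloaddition of unactivated dienes with alkenes, which runs through a rhodacycle at low temperature where the small energy differences between the transition states count for more. It comes back to the route at 10 and makes no new compound: none F0.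

Step 2 (α-methylenation of the keto aldehyde). The unprotected methyl ketone may enter intramolecular aldol or Mannich reactions under amine catalysis, and the chemoselectivity of the following reduction depends on it. Fallback: from 2 the aldehyde would be masked selectively (HC(OMe)3, MeOH, PPTS, rt; an aldehyde acetalises much faster than a methyl ketone) as (5S)-7,7-dimethoxy-5-(prop-1-en-2-yl)heptan-2-one F1. Horner–Wadsworth–Emmons olefination of the now unique ketone under the conditions of step 4 should give methyl (2E,6S)-8,8-dimethoxy-3-methyl-6-(prop-1-en-2-yl)oct-2-enoate F2. Aqueous acetic acid in THF frees methyl (2E,6S)-3-methyl-8-oxo-6-(prop-1-en-2-yl)oct-2-enoate F3, which has no ketone and is α-methylenated as in step 2 to methyl (2E,6R)-3,7-dimethyl-6-(3-oxoprop-1-en-2-yl)octa-2,7-dienoate F4. Luche reduction (NaBH4, CeCl3·7H2O, MeOH, 0 °C) then comes back to the route at 5.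

Step 15 (directed hydrogenation). The exocyclic trisubstituted alkene lies between two quaternary carbons, so hydrogenation may be sluggish or lose its direction, and the alkene may migrate towards the ketone. Fallback: from 19 the hydroxy ketone would be closed (MeOH, HC(OMe)3, PPTS; only the (Z)-alkene can close) to the bicyclic ketal (8aR)-2-methoxy-2,5,5,8a-tetramethyl-3,5,6,7,8,8a-hexahydro-2H-chromene F5 (both C2 epimers). Heterogeneous hydrogenation (H2, PtO2, EtOAc) should add hydrogen to the face away from the angular methyl, as in 4,4-dimethyl-Δ5-steroids, and give the trans-fused (4aR,8aR)-2-methoxy-2,5,5,8a-tetramethyloctahydro-2H-chromene F6 (both C2 epimers). Mild aqueous acid then comes back to the route at 20.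

Further compounds
F0 | step 8 | none | none
F1 | step 2 | (5S)-7,7-dimethoxy-5-(prop-1-en-2-yl)heptan-2-one | C=C(C)[C@H](CC(OC)OC)CCC(C)=O
F2 | step 2 | methyl (2E,6S)-8,8-dimethoxy-3-methyl-6-(prop-1-en-2-yl)oct-2-enoate | C=C(C)[C@H](CC(OC)OC)CC/C(C)=C/C(=O)OC
F3 | step 2 | methyl (2E,6S)-3-methyl-8-oxo-6-(prop-1-en-2-yl)oct-2-enoate | C=C(C)[C@H](CC=O)CC/C(C)=C/C(=O)OC
F4 | step 2 | methyl (2E,6R)-3,7-dimethyl-6-(3-oxoprop-1-en-2-yl)octa-2,7-dienoate | C=C(C)[C@H](C(=C)C=O)CC/C(C)=C/C(=O)OC
F5 | step 15 | (8aR)-2-methoxy-2,5,5,8a-tetramethyl-3,5,6,7,8,8a-hexahydro-2H-chromene (C2 epimers, C2 left open in the SMILES) | COC1(C)CC=C2C(C)(C)CCC[C@@]2(C)O1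
F6 | step 15 | (4aR,8aR)-2-methoxy-2,5,5,8a-tetramethyloctahydro-2H-chromene (C2 epimers, C2 left open in the SMILES) | COC1(C)CC[C@@H]2C(C)(C)CCC[C@@]2(C)O1
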